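**Strategy.** The oxocane of the target (ring O, C6–C12; numbering from the alkyne terminus) is read as the periphery of a 1-oxoniabicyclo[3.3.0]octane, because its oxygen and C9 divide the eight-membered ring into two five-atom halves and C9/C10 and C13 carry oxygen. A 2,5-trans tetrahydrofuran (O, C6–C9) bearing a C10 tert-butyl carbonate and a trans-12,13-epoxide is treated with a Lewis acid: the ring oxygen opens the epoxide at C12 and the carbonate then cleaves the shared O–C9 bond. One operation forms the oxocane, sets C12 and C9 by two stereospecific inversions and delivers the cis-9,10-diol (as carbonate) and the C13 hydroxyl.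

Key step: step 12

Remark: the SMILES is read as the (3Z,6R,7R,9R,10S,12R,13S) isomer (C1 = alkyne CH to C15; TBS = tert-butyldimethylsilyl, TIPS = triisopropylsilyl), and (2R,3R)-1,2:3,4-diepoxybutane and the L-fructose-derived (ent-)Shi ketone are taken as purchasable.

Step 1
Reactants: 1 (2R,3R)-1,2:3,4-diepoxybutane; 2 tert-butyldimethyl(prop-2-yn-1-yloxy)silane
Product: 3 (1R)-5-(TBS-oxy)-1-[(2R)-oxiran-2-yl]pent-3-yn-1-ol
Conditions: n-BuLi, THF, −78 °C; BF3·OEt2; then 1 (2 equiv), −78 °C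
Reagents that add atoms: none
Why: Yamaguchi–Hirao alkynylation, in which the BF3-activated lithium acetylide of 2 opens one terminal epoxide of the C2-symmetric bis-epoxide at its CH2 carbon, so the two purchased stereocentres (later C6 and C7) are untouched and an excess of 1 should hold back double opening.

Step 2
Reactants: 3 (1R)-5-(TBS-oxy)-1-[(2R)-oxiran-2-yl]pent-3-yn-1-ol
Product: 4 (2R)-2-[(1R)-1,5-bis(TBS-oxy)pent-3-yn-1-yl]oxirane
Conditions: TBSCl, imidazole, DMF, rt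
Reagents that add atoms: tert-butyldimethylsilyl chloride CC(C)(C)[Si](C)(C)Cl
Why: Standard silylation under non-basic conditions that should avoid Payne rearrangement of the 2,3-epoxy alcohol; the silyl ether later keeps the C7 oxygen from acting as a neighbouring group.

Step 3
Reactants: 4 (2R)-2-[(1R)-1,5-bis(TBS-oxy)pent-3-yn-1-yl]oxirane; 5 vinylmagnesium bromide
Product: 6 (4R,5R)-5,9-bis(TBS-oxy)non-1-en-7-yn-4-ol
Conditions: CuI (10 mol %), THF, −40 to −20 °C
Reagents that add atoms: none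
Why: Copper-catalysed Grignard opening of a terminal epoxide at the unhindered CH2 carbon should give the homoallylic alcohol with the C6 carbinol configuration retained, at a temperature where 1,2-silyl migration is slow.

Step 4
Reactants: 6 (4R,5R)-5,9-bis(TBS-oxy)non-1-en-7-yn-4-ol
Product: 7 (5R,6R)-5-(TBS-oxy)non-8-en-2-yne-1,6-diol
Conditions: CSA (10 mol %), MeOH–CH2Cl2, 0 °C
Reagents that add atoms: none
Why: Acid-catalysed methanolysis should cleave the primary propargylic TBS ether much faster than the hindered secondary one.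

Step 5
Reactants: 7 (5R,6R)-5-(TBS-oxy)non-8-en-2-yne-1,6-diol
Product: 8 (2Z,5R,6R)-5-(TBS-oxy)nona-2,8-diene-1,6-diol
Conditions: H2 (1 atm), Lindlar catalyst, quinoline, EtOAc, rt
Reagents that add atoms: none
Why: Lindlar semihydrogenation gives the (Z)-allylic alcohol by syn addition of hydrogen; the alkyne binds the poisoned catalyst far more strongly than the terminal alkene and the reaction is stopped after one equivalent.

Step 6
Reactants: 8 (2Z,5R,6R)-5-(TBS-oxy)nona-2,8-diene-1,6-diol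
Product: 10 (1S)-1-[(2S,4R,5R)-4-(TBS-oxy)-5-(prop-2-en-1-yl)oxolan-2-yl]ethane-1,2-diol, via epoxy alcohol 9 (not isolated)
Conditions: Ti(OiPr)4 (20 mol %), L-(+)-DET (24 mol %), TBHP, 4 Å MS, CH2Cl2, −20 °C; then CSA (10 mol %), 0 °C
Reagents that add atoms: tert-butyl hydroperoxide CC(C)(C)OO
Why: Sharpless asymmetric epoxidation with L-(+)-DET should give the (2S,3R)-epoxy alcohol 9 under reagent control, and acid then triggers a stereospecific 5-exo-tet opening by the C6 hydroxyl at the distal epoxide carbon with inversion, which sets C9 (S) and C10 (S) and the 2,5-trans ring.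

Step 7
Reactants: 10 (1S)-1-[(2S,4R,5R)-4-(TBS-oxy)-5-(prop-2-en-1-yl)oxolan-2-yl]ethane-1,2-diol
Product: 12 (2S)-2-[(2S,4R,5R)-4-(TBS-oxy)-5-(prop-2-en-1-yl)oxolan-2-yl]oxirane, via primary tosylate 11 (not isolated)
Conditions: NaH, N-tosylimidazole, THF, 0 °C to rt
Reagents that add atoms: none
Why: One-pot diol-to-epoxide conversion in which the primary alkoxide is sulfonylated selectively and the neighbouring secondary alkoxide closes the oxirane by 3-exo-tet displacement, so C10 keeps its configuration.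

Step 8
Reactants: 12 (2S)-2-[(2S,4R,5R)-4-(TBS-oxy)-5-(prop-2-en-1-yl)oxolan-2-yl]oxirane; 13 but-1-yne
Product: 14 (1S)-1-[(2S,4R,5R)-4-(TBS-oxy)-5-(prop-2-en-1-yl)oxolan-2-yl]hex-3-yn-1-ol
Conditions: n-BuLi, THF, −78 °C; BF3·OEt2; then 12, −78 °C
Reagents that add atoms: none
Why: Yamaguchi–Hirao alkynylation in which lithium butynylide opens the terminal epoxide at CH2, leaving the C10 stereocentre untouched.

Step 9
Reactants: 14 (1S)-1-[(2S,4R,5R)-4-(TBS-oxy)-5-(prop-2-en-1-yl)oxolan-2-yl]hex-3-yn-1-ol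
Product: 15 (1S,3E)-1-[(2S,4R,5R)-4-(TBS-oxy)-5-(prop-2-en-1-yl)oxolan-2-yl]hex-3-en-1-ol
Conditions: Na, NH3(l), THF, −78 to −33 °C; NH4Cl
Reagents that add atoms: none
Why: Dissolving-metal reduction of the internal alkyne proceeds through the trans vinyl radical anion to the (E)-alkene, while the isolated terminal alkene, the silyl ether and the ring ether are inert.

Step 10
Reactants: 15 (1S,3E)-1-[(2S,4R,5R)-4-(TBS-oxy)-5-(prop-2-en-1-yl)oxolan-2-yl]hex-3-en-1-ol
Product: 16 tert-butyl (1S,3E)-1-[(2S,4R,5R)-4-(TBS-oxy)-5-(prop-2-en-1-yl)oxolan-2-yl]hex-3-en-1-yl carbonate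
Conditions: Boc2O, DMAP, MeCN, rt
Reagents that add atoms: di-tert-butyl dicarbonate CC(C)(C)OC(=O)OC(=O)OC(C)(C)C
Why: DMAP-catalysed acylation of the secondary alcohol installs the carbonate that serves as the internal nucleophile of the key step.

Step 11
Reactants: 16 tert-butyl (1S,3E)-1-[(2S,4R,5R)-4-(TBS-oxy)-5-(prop-2-en-1-yl)oxolan-2-yl]hex-3-en-1-yl carbonate
Product: 17 tert-butyl (1S)-2-[(2S,3S)-3-ethyloxiran-2-yl]-1-[(2S,4R,5R)-4-(TBS-oxy)-5-(prop-2-en-1-yl)oxolan-2-yl]ethyl carbonate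
Conditions: ent-Shi ketone (30 mol %), Oxone, K2CO3, Bu4NHSO4, MeCN–DMM, aq. borate buffer (pH 10.5), 0 °C
Reagents that add atoms: potassium peroxymonosulfate (Oxone) [K+].[O-]S(=O)(=O)OO
Why: Shi asymmetric epoxidation, in which the dioxirane of the L-fructose-derived ketone epoxidises the trans-1,2-disubstituted alkene through a spiro transition state to the (12S,13S)-epoxide under reagent control, while the monosubstituted terminal alkene reacts far more slowly.

Step 12
Reactants: 17 tert-butyl (1S)-2-[(2S,3S)-3-ethyloxiran-2-yl]-1-[(2S,4R,5R)-4-(TBS-oxy)-5-(prop-2-en-1-yl)oxolan-2-yl]ethyl carbonate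
Product: 20 (2R,3R,5R,6S,8R)-3-(TBS-oxy)-8-[(1S)-1-hydroxypropyl]-2-(prop-2-en-1-yl)oxocane-5,6-diyl carbonate (cyclic 5,6-carbonate), via bicyclic oxonium ion 18 (not isolated), via tert-butoxydioxolanylium ion 19 (not isolated)
Conditions: BF3·OEt2 (30 mol %), CH2Cl2, −78 to −40 °C; aq. NaHCO3
Reagents that add atoms: none
Why: Proposed new method: BF3 activates the trans-epoxide and the tetrahydrofuran oxygen opens it at C12 in a 5-exo-tet mode with inversion to give the cis-fused 1-oxoniabicyclo[3.3.0]octane 18, whose bridgehead C9–O bond is then cleaved with inversion by the carbonyl oxygen of the C10 carbonate (5-exo-tet, ion 19), after which loss of isobutene leaves the cyclic carbonate and the released proton returns the Lewis acid. The closest known reaction type is the bromonium-induced ring expansion of tetrahydrofurans to eight-membered bromo ethers with tert-butyl carbonate trapping, together with Lewis acid epoxide-opening cascades ended by tert-butyl carbonates; new here is the epoxide as trigger of the ring expansion. The oxocane is not closed directly but results as the periphery of the two five-membered closures once the shared O–C9 bond breaks. C12 (R) is fixed by the reagent-controlled epoxide through one SN2 inversion, C13 keeps its C–O bond, and C9 (R) arises by SN2 inversion of the 9S centre with the new C9–O bond held cis to C10–O by the five-membered carbonate. The step needs the ether oxygen to outrun the carbonate carbonyl at the activated epoxide (5-exo by the more basic sp3 oxygen against 6-exo by the carbonyl) and needs the oxonium ion to open at C9 and not at C6 or C12, which is secured because only C9 lies within reach of the carbonate in a five-membered exo transition state and the C7 silyl ether cannot participate.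

Step 13
Reactants: 20 (2R,3R,5R,6S,8R)-3-(TBS-oxy)-8-[(1S)-1-hydroxypropyl]-2-(prop-2-en-1-yl)oxocane-5,6-diyl carbonate
Product: 22 5,6-O-isopropylidene acetal of (2R,3R,5R,6S,8R)-3-(TBS-oxy)-8-[(1S)-1-hydroxypropyl]-2-(prop-2-en-1-yl)oxocane-5,6-diol, via triol 21 (not isolated)
Conditions: K2CO3 (20 mol %), MeOH, rt; then 2,2-dimethoxypropane, PPTS, acetone, rt
Reagents that add atoms: 2,2-dimethoxypropane COC(C)(C)OC
Why: Base-catalysed transesterification releases the cis-diol, and acid-catalysed ketal exchange should then engage only the cis-vicinal diol in a five-membered dioxolane, leaving the C13 hydroxyl free.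

Step 14
Reactants: 22 5,6-O-isopropylidene acetal of (2R,3R,5R,6S,8R)-3-(TBS-oxy)-8-[(1S)-1-hydroxypropyl]-2-(prop-2-en-1-yl)oxocane-5,6-diol
Product: 23 5,6-O-isopropylidene acetal of 2-[(2R,3R,5R,6S,8R)-3-(TBS-oxy)-5,6-dihydroxy-8-[(1S)-1-hydroxypropyl]oxocan-2-yl]acetaldehyde
Conditions: O3, CH2Cl2, −78 °C; then PPh3
Reagents that add atoms: ozone [O-][O+]=O
Why: Ozonolysis with reductive work-up cleaves the only alkene to the aldehyde without touching ether, acetal, silyl ether or alcohol.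

Step 15
Reactants: 23 5,6-O-isopropylidene acetal of 2-[(2R,3R,5R,6S,8R)-3-(TBS-oxy)-5,6-dihydroxy-8-[(1S)-1-hydroxypropyl]oxocan-2-yl]acetaldehyde; 24 1,3-bis(triisopropylsilyl)prop-1-yne
Product: 25 5,6-O-isopropylidene acetal of (2R,3R,5R,6S,8R)-3-(TBS-oxy)-8-[(1S)-1-hydroxypropyl]-2-[(2Z)-5-(triisopropylsilyl)pent-2-en-4-yn-1-yl]oxocane-5,6-diol
Conditions: 24, n-BuLi, THF, −20 °C; then 23, −78 °C to rt
Reagents that add atoms: none
Why: Yamamoto–Peterson olefination, in which the lithiated bis-silyl propyne adds to the aldehyde and the bulky β-silyl alkoxide collapses by syn elimination to the (Z)-enyne, with one extra equivalent of reagent covering the free hydroxyl.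

Step 16
Reactants: 25 5,6-O-isopropylidene acetal of (2R,3R,5R,6S,8R)-3-(TBS-oxy)-8-[(1S)-1-hydroxypropyl]-2-[(2Z)-5-(triisopropylsilyl)pent-2-en-4-yn-1-yl]oxocane-5,6-diol
Product: 26 5,6-O-isopropylidene acetal of (2R,3R,5R,6S,8R)-8-[(1S)-1-hydroxypropyl]-2-[(2Z)-pent-2-en-4-yn-1-yl]oxocane-3,5,6-triol
Conditions: TBAF, THF, 0 °C to rt
Reagents that add atoms: none
Why: Fluoride-mediated desilylation removes the alkynyl TIPS group and the secondary TBS ether in one operation, while acetal and enyne are stable.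

Step 17
Reactants: 26 5,6-O-isopropylidene acetal of (2R,3R,5R,6S,8R)-8-[(1S)-1-hydroxypropyl]-2-[(2Z)-pent-2-en-4-yn-1-yl]oxocane-3,5,6-triol
Product: 27 (2R,3R,5R,6S,8R)-8-[(1S)-1-acetoxypropyl]-5,6-(isopropylidenedioxy)-2-[(2Z)-pent-2-en-4-yn-1-yl]oxocan-3-yl acetate
Conditions: Ac2O, pyridine, DMAP, CH2Cl2, rt
Reagents that add atoms: acetic anhydride CC(=O)OC(C)=O
Why: DMAP-catalysed acetylation of the C7 and C13 secondary alcohols, which are the only free hydroxyls.

Step 18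
Reactants: 27 (2R,3R,5R,6S,8R)-8-[(1S)-1-acetoxypropyl]-5,6-(isopropylidenedioxy)-2-[(2Z)-pent-2-en-4-yn-1-yl]oxocan-3-yl acetate
Product: 28 (2R,3R,5R,6S,8R)-8-[(1S)-1-acetoxypropyl]-5,6-dihydroxy-2-[(2Z)-pent-2-en-4-yn-1-yl]oxocan-3-yl acetate (target)
Conditions: AcOH–H2O (4:1), 40 °C
Reagents that add atoms: none
Why: Mild acid hydrolysis of the dioxolane should free the cis-9,10-diol while the secondary acetates and the enyne survive, at a temperature that keeps acyl migration slow.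

**Compound list**

1 | (2R,3R)-1,2:3,4-diepoxybutane | C1O[C@H]1[C@H]1CO1 | starting material
2 | tert-butyldimethyl(prop-2-yn-1-yloxy)silane | C#CCO[Si](C)(C)C(C)(C)C | starting material
3 | (1R)-5-[(tert-butyldimethylsilyl)oxy]-1-[(2R)-oxiran-2-yl]pent-3-yn-1-ol | C1O[C@H]1[C@H](O)CC#CCO[Si](C)(C)C(C)(C)C | intermediate
4 | (2R)-2-[(1R)-1,5-bis[(tert-butyldimethylsilyl)oxy]pent-3-yn-1-yl]oxirane | C1O[C@H]1[C@H](O[Si](C)(C)C(C)(C)C)CC#CCO[Si](C)(C)C(C)(C)C | intermediate
5 | vinylmagnesium bromide | C=C[Mg]Br | starting material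
6 | (4R,5R)-5,9-bis[(tert-butyldimethylsilyl)oxy]non-1-en-7-yn-4-ol | C=CC[C@@H](O)[C@H](O[Si](C)(C)C(C)(C)C)CC#CCO[Si](C)(C)C(C)(C)C | intermediate
7 | (5R,6R)-5-[(tert-butyldimethylsilyl)oxy]non-8-en-2-yne-1,6-diol | C=CC[C@@H](O)[C@H](O[Si](C)(C)C(C)(C)C)CC#CCO | intermediate
8 | (2Z,5R,6R)-5-[(tert-butyldimethylsilyl)oxy]nona-2,8-diene-1,6-diol | C=CC[C@@H](O)[C@H](O[Si](C)(C)C(C)(C)C)C/C=C\CO | intermediate
9 | (2R,3R)-2-[(tert-butyldimethylsilyl)oxy]-1-[(2R,3S)-3-(hydroxymethyl)oxiran-2-yl]hex-5-en-3-ol | C=CC[C@@H](O)[C@H](O[Si](C)(C)C(C)(C)C)C[C@H]1O[C@H]1CO | intermediate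
10 | (1S)-1-[(2S,4R,5R)-4-[(tert-butyldimethylsilyl)oxy]-5-(prop-2-en-1-yl)oxolan-2-yl]ethane-1,2-diol | C=CC[C@H]1O[C@@H](C[C@H]1O[Si](C)(C)C(C)(C)C)[C@@H](O)CO | intermediate
11 | (2S)-2-hydroxy-2-[(2S,4R,5R)-4-[(tert-butyldimethylsilyl)oxy]-5-(prop-2-en-1-yl)oxolan-2-yl]ethyl 4-methylbenzenesulfonate | C=CC[C@H]1O[C@@H](C[C@H]1O[Si](C)(C)C(C)(C)C)[C@@H](O)COS(=O)(=O)c1ccc(C)cc1 | intermediate
12 | (2S)-2-[(2S,4R,5R)-4-[(tert-butyldimethylsilyl)oxy]-5-(prop-2-en-1-yl)oxolan-2-yl]oxirane | C=CC[C@H]1O[C@@H](C[C@H]1O[Si](C)(C)C(C)(C)C)[C@@H]1CO1 | intermediate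
13 | but-1-yne | CCC#C | starting material
14 | (1S)-1-[(2S,4R,5R)-4-[(tert-butyldimethylsilyl)oxy]-5-(prop-2-en-1-yl)oxolan-2-yl]hex-3-yn-1-ol | C=CC[C@H]1O[C@@H](C[C@H]1O[Si](C)(C)C(C)(C)C)[C@@H](O)CC#CCC | intermediate
15 | (1S,3E)-1-[(2S,4R,5R)-4-[(tert-butyldimethylsilyl)oxy]-5-(prop-2-en-1-yl)oxolan-2-yl]hex-3-en-1-ol | C=CC[C@H]1O[C@@H](C[C@H]1O[Si](C)(C)C(C)(C)C)[C@@H](O)C/C=C/CC | intermediate
16 | tert-butyl (1S,3E)-1-[(2S,4R,5R)-4-[(tert-butyldimethylsilyl)oxy]-5-(prop-2-en-1-yl)oxolan-2-yl]hex-3-en-1-yl carbonate | C=CC[C@H]1O[C@@H](C[C@H]1O[Si](C)(C)C(C)(C)C)[C@@H](OC(=O)OC(C)(C)C)C/C=C/CC | intermediate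
17 | tert-butyl (1S)-2-[(2S,3S)-3-ethyloxiran-2-yl]-1-[(2S,4R,5R)-4-[(tert-butyldimethylsilyl)oxy]-5-(prop-2-en-1-yl)oxolan-2-yl]ethyl carbonate | C=CC[C@H]1O[C@@H](C[C@H]1O[Si](C)(C)C(C)(C)C)[C@@H](OC(=O)OC(C)(C)C)C[C@@H]1O[C@H]1CC | intermediate
18 | cis-fused 1-oxoniabicyclo[3.3.0]octane ion (O+ bonded to C6, C9 and C12; 6R,7R,9S,10S,12R,13S), zwitterion with the C13 trifluoroborato alkoxide | C=CC[C@H]1[O+]2[C@@H](C[C@H]1O[Si](C)(C)C(C)(C)C)[C@@H](OC(=O)OC(C)(C)C)C[C@@H]2[C@H](CC)O[B-](F)(F)F | intermediate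
19 | 2-tert-butoxy-1,3-dioxolan-2-ylium ion spanning O9 and O10 of the oxocane (6R,7R,9R,10S,12R,13S), zwitterion with the C13 trifluoroborato alkoxide | C=CC[C@H]1O[C@@H]([C@H](CC)O[B-](F)(F)F)C[C@@H]2OC(OC(C)(C)C)=[O+][C@@H]2C[C@H]1O[Si](C)(C)C(C)(C)C | intermediate
20 | (2R,3R,5R,6S,8R)-3-[(tert-butyldimethylsilyl)oxy]-8-[(1S)-1-hydroxypropyl]-2-(prop-2-en-1-yl)oxocane-5,6-diyl carbonate (cyclic) | C=CC[C@H]1O[C@@H]([C@H](CC)O)C[C@@H]2OC(=O)O[C@@H]2C[C@H]1O[Si](C)(C)C(C)(C)C | intermediate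
21 | (2R,3R,5R,6S,8R)-3-[(tert-butyldimethylsilyl)oxy]-8-[(1S)-1-hydroxypropyl]-2-(prop-2-en-1-yl)oxocane-5,6-diol | C=CC[C@H]1O[C@@H]([C@H](CC)O)C[C@H](O)[C@H](O)C[C@H]1O[Si](C)(C)C(C)(C)C | intermediate
22 | 5,6-O-isopropylidene acetal of 21 | C=CC[C@H]1O[C@@H]([C@H](CC)O)C[C@@H]2OC(C)(C)O[C@@H]2C[C@H]1O[Si](C)(C)C(C)(C)C | intermediate
23 | 5,6-O-isopropylidene acetal of 2-[(2R,3R,5R,6S,8R)-3-[(tert-butyldimethylsilyl)oxy]-5,6-dihydroxy-8-[(1S)-1-hydroxypropyl]oxocan-2-yl]acetaldehyde | O=CC[C@H]1O[C@@H]([C@H](CC)O)C[C@@H]2OC(C)(C)O[C@@H]2C[C@H]1O[Si](C)(C)C(C)(C)C | intermediate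
24 | 1,3-bis(triisopropylsilyl)prop-1-yne | CC(C)[Si](C(C)C)(C(C)C)CC#C[Si](C(C)C)(C(C)C)C(C)C | starting material
25 | 5,6-O-isopropylidene acetal of (2R,3R,5R,6S,8R)-3-[(tert-butyldimethylsilyl)oxy]-8-[(1S)-1-hydroxypropyl]-2-[(2Z)-5-(triisopropylsilyl)pent-2-en-4-yn-1-yl]oxocane-5,6-diol | CC(C)[Si](C(C)C)(C(C)C)C#C/C=C\C[C@H]1O[C@@H]([C@H](CC)O)C[C@@H]2OC(C)(C)O[C@@H]2C[C@H]1O[Si](C)(C)C(C)(C)C | intermediate
26 | 5,6-O-isopropylidene acetal of (2R,3R,5R,6S,8R)-8-[(1S)-1-hydroxypropyl]-2-[(2Z)-pent-2-en-4-yn-1-yl]oxocane-3,5,6-triol | C#C/C=C\C[C@H]1O[C@@H]([C@H](CC)O)C[C@@H]2OC(C)(C)O[C@@H]2C[C@H]1O | intermediate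
27 | (2R,3R,5R,6S,8R)-8-[(1S)-1-acetoxypropyl]-5,6-(isopropylidenedioxy)-2-[(2Z)-pent-2-en-4-yn-1-yl]oxocan-3-yl acetate | C#C/C=C\C[C@H]1O[C@@H]([C@H](CC)OC(C)=O)C[C@@H]2OC(C)(C)O[C@@H]2C[C@H]1OC(C)=O | intermediate
28 | (2R,3R,5R,6S,8R)-8-[(1S)-1-acetoxypropyl]-5,6-dihydroxy-2-[(2Z)-pent-2-en-4-yn-1-yl]oxocan-3-yl acetate (CNP0314743.1) | C#C/C=C\C[C@H]1O[C@@H]([C@H](CC)OC(C)=O)C[C@H](O)[C@H](O)C[C@H]1OC(C)=O | target

**Step count.** Total: 18 steps. Longest linear sequence: 18 steps (1 to 28, fully linear).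

**Steps most likely to fail**

Step 12 (bears the label). The carbonate carbonyl may capture the activated epoxide directly in a 6-exo mode, or the epoxide may rearrange by hydride shift, before the ether oxygen engages; either consumes the substrate without ring expansion. Fallback (sets out from 14, rejoins at 22): semihydrogenation of 14 (H2, Lindlar catalyst, quinoline) should give the (Z)-homoallylic alcohol F1, and Boc2O/DMAP its tert-butyl carbonate F2. Treatment of F2 with BDSB (bromodiethylsulfonium bromopentachloroantimonate) in MeNO2 at low temperature is the established bromonium-induced ring expansion of this substrate class. The more electron-rich 1,2-disubstituted alkene forms the bromonium ion, the ring oxygen attacks C12 anti to bromine with the C13 chain on the convex face of the bicyclic oxonium ion, and the carbonate opens C9; this should give the (12R,13R)-bromo oxocane carbonate F3. SN2 displacement of the secondary bromide by caesium acetate (18-crown-6, DMF, 60 °C) inverts C13 to give the acetate carbonate F4. The conditions of step 13 (K2CO3, MeOH, which here also removes the acetate; then 2,2-dimethoxypropane, PPTS) return 22.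

Step 6. The (Z)-allylic alcohol may epoxidise slowly with eroded face selectivity, and the cis-epoxide may cyclise incompletely or in the 6-endo sense. Fallback (sets out from 7, rejoins at 12): trans-reduction of the propargylic alcohol 7 with Red-Al (THF, 0 °C) should give the (E)-allylic alcohol F5, the substrate class for which the Sharpless epoxidation is fastest and most selective. Epoxidation with D-(−)-DET gives the (2R,3R)-epoxy alcohol F6, which cyclises under the same acid treatment (5-exo, inversion at C9) to the C10-epimeric diol F7. Selective benzoylation of the primary hydroxyl (BzCl, 2,4,6-collidine, −40 °C) gives the hydroxy benzoate F8 and mesylation (MsCl, Et3N) the mesylate benzoate F9. K2CO3 in MeOH then removes the benzoate, and the primary alkoxide displaces the mesylate with inversion at C10 to give 12.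

Step 15. The strongly basic lithium reagent may cause β-elimination of the ring oxygen from the enolisable β-alkoxy aldehyde (ring opening), and Z selectivity may erode. Fallback (sets out from 23, rejoins at 26): Stork–Zhao olefination of 23 (Ph3P+CH2I I−, NaHMDS, THF–DMPU, −78 °C) should give the (Z)-vinyl iodide F10 under less basic conditions. Sonogashira coupling with ethynyltrimethylsilane (Pd(PPh3)4, CuI, Et3N) gives the TMS enyne F11 with retention of alkene geometry, and TBAF as in step 16 removes both silyl groups to give 26.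

**Further compounds**

F1 | step 12 | (1S,3Z)-1-[(2S,4R,5R)-4-[(tert-butyldimethylsilyl)oxy]-5-(prop-2-en-1-yl)oxolan-2-yl]hex-3-en-1-ol | C=CC[C@H]1O[C@@H](C[C@H]1O[Si](C)(C)C(C)(C)C)[C@@H](O)C/C=C\CC
F2 | step 12 | tert-butyl (1S,3Z)-1-[(2S,4R,5R)-4-[(tert-butyldimethylsilyl)oxy]-5-(prop-2-en-1-yl)oxolan-2-yl]hex-3-en-1-yl carbonate | C=CC[C@H]1O[C@@H](C[C@H]1O[Si](C)(C)C(C)(C)C)[C@@H](OC(=O)OC(C)(C)C)C/C=C\CC
F3 | step 12 | (2R,3R,5R,6S,8R)-8-[(1R)-1-bromopropyl]-3-[(tert-butyldimethylsilyl)oxy]-2-(prop-2-en-1-yl)oxocane-5,6-diyl carbonate (cyclic) | C=CC[C@H]1O[C@@H]([C@@H](CC)Br)C[C@@H]2OC(=O)O[C@@H]2C[C@H]1O[Si](C)(C)C(C)(C)C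
F4 | step 12 | (2R,3R,5R,6S,8R)-8-[(1S)-1-acetoxypropyl]-3-[(tert-butyldimethylsilyl)oxy]-2-(prop-2-en-1-yl)oxocane-5,6-diyl carbonate (cyclic) | C=CC[C@H]1O[C@@H]([C@H](CC)OC(C)=O)C[C@@H]2OC(=O)O[C@@H]2C[C@H]1O[Si](C)(C)C(C)(C)C
F5 | step 6 | (2E,5R,6R)-5-[(tert-butyldimethylsilyl)oxy]nona-2,8-diene-1,6-diol | C=CC[C@@H](O)[C@H](O[Si](C)(C)C(C)(C)C)C/C=C/CO
F6 | step 6 | (2R,3R)-2-[(tert-butyldimethylsilyl)oxy]-1-[(2R,3R)-3-(hydroxymethyl)oxiran-2-yl]hex-5-en-3-ol | C=CC[C@@H](O)[C@H](O[Si](C)(C)C(C)(C)C)C[C@H]1O[C@@H]1CO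
F7 | step 6 | (1R)-1-[(2S,4R,5R)-4-[(tert-butyldimethylsilyl)oxy]-5-(prop-2-en-1-yl)oxolan-2-yl]ethane-1,2-diol | C=CC[C@H]1O[C@@H](C[C@H]1O[Si](C)(C)C(C)(C)C)[C@H](O)CO
F8 | step 6 | (2R)-2-hydroxy-2-[(2S,4R,5R)-4-[(tert-butyldimethylsilyl)oxy]-5-(prop-2-en-1-yl)oxolan-2-yl]ethyl benzoate | C=CC[C@H]1O[C@@H](C[C@H]1O[Si](C)(C)C(C)(C)C)[C@H](O)COC(=O)c1ccccc1
F9 | step 6 | (2R)-2-(methanesulfonyloxy)-2-[(2S,4R,5R)-4-[(tert-butyldimethylsilyl)oxy]-5-(prop-2-en-1-yl)oxolan-2-yl]ethyl benzoate | C=CC[C@H]1O[C@@H](C[C@H]1O[Si](C)(C)C(C)(C)C)[C@H](OS(C)(=O)=O)COC(=O)c1ccccc1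
F10 | step 15 | 5,6-O-isopropylidene acetal of (2R,3R,5R,6S,8R)-3-[(tert-butyldimethylsilyl)oxy]-8-[(1S)-1-hydroxypropyl]-2-[(2Z)-3-iodoprop-2-en-1-yl]oxocane-5,6-diol | I/C=C\C[C@H]1O[C@@H]([C@H](CC)O)C[C@@H]2OC(C)(C)O[C@@H]2C[C@H]1O[Si](C)(C)C(C)(C)C
F11 | step 15 | 5,6-O-isopropylidene acetal of (2R,3R,5R,6S,8R)-3-[(tert-butyldimethylsilyl)oxy]-8-[(1S)-1-hydroxypropyl]-2-[(2Z)-5-(trimethylsilyl)pent-2-en-4-yn-1-yl]oxocane-5,6-diol | C[Si](C)(C)C#C/C=C\C[C@H]1O[C@@H]([C@H](CC)O)C[C@@H]2OC(C)(C)O[C@@H]2C[C@H]1O[Si](C)(C)C(C)(C)C
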